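The plan cuts the two C7–aryl bonds that join the carbinol carbons C7 and C7′ to the terminal veratryl rings (C, C′). Each C7 lies next to an 8S carbon whose oxygen is bound to C4 of a guaiacyl ring (A, A′) on the central oxolane (ring B). The lactate-derived C8 centres can therefore steer both additions. One double, non-chelated Felkin–Anh arylation makes two C–C bonds and both 7R (erythro) centres and finishes the synthesis. Its precursor is the (2S,3S,4S,5R)-2,5-diaryl-3,4-dimethyloxolane in which the C4 oxygen of ring A and of ring A′ each bears an (S)-CH(CH3)CHO unit. It is reached through a cis-lactone, a hemiketal reduction and a double Mitsunobu etherification.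

Key step: step 11

Numbering: ring B is O1, C2–C5; in each side chain C7 is the carbinol carbon, C8 the aryloxy-bearing carbon and C9 its methyl group. Read from the SMILES, ring B is 2S,3S,4S,5R (2,3-trans, 3,4-trans, 4,5-cis, 2,5-cis) and both side chains are 7R,8S (erythro).

Assumption: (R)-TRIP directs the crotyl group to the Re face of 1, as it does with benzaldehyde; if the sense proved opposite, (S)-TRIP would be used with no other change.

Step 1
Reactants: 1 4-benzyloxy-3-methoxybenzaldehyde; 2 (Z)-crotylboronic acid pinacol ester
Product: 3 (1R,2S)-1-(4-benzyloxy-3-methoxyphenyl)-2-methylbut-3-en-1-ol (syn)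
Conditions: (R)-TRIP [(R)-3,3′-bis(2,4,6-triisopropylphenyl)-1,1′-binaphthyl-2,2′-diyl hydrogen phosphate, 5 mol %], 4 Å MS, toluene, −30 °C; aq NaHCO3
Reagents that add atoms: none
Why: Brønsted-acid-catalysed asymmetric crotylboration through a closed chair Zimmerman–Traxler transition state, in which the Z geometry of 2 becomes the syn C1/C2 relationship and the phosphoric acid bound to a boronate oxygen opens the Re face of 1 to set 1R (hence 2S); these centres become C5 and C4 of ring B.

Step 2
Reactants: 3 (1R,2S)-1-(4-benzyloxy-3-methoxyphenyl)-2-methylbut-3-en-1-ol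
Product: 5 (1R,2S)-1-(4-benzyloxy-3-methoxyphenyl)-2-methylbutane-1,4-diol, via B-alkyl-9-BBN adduct 4 (not isolated)
Conditions: 9-BBN-H (2.5 equiv), THF, 0 °C → rt; then 3 M NaOH, 30% H2O2, 0 °C → rt
Reagents that add atoms: hydrogen peroxide, OO
Why: Anti-Markovnikov hydroboration–oxidation, in which the bulky borane places boron on the terminal carbon of the monosubstituted alkene and C–B oxidation leaves the two stereocentres, the benzyl ether and the arene untouched.

Step 3
Reactants: 5 (1R,2S)-1-(4-benzyloxy-3-methoxyphenyl)-2-methylbutane-1,4-diol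
Product: 7 (4S,5R)-5-(4-benzyloxy-3-methoxyphenyl)-4-methyloxolan-2-one, via lactol 6 (not isolated)
Conditions: TEMPO (20 mol %), PhI(OAc)2 (2.5 equiv), CH2Cl2, rt
Reagents that add atoms: none
Why: Oxoammonium-catalysed (TEMPO) oxidative lactonisation of a 1,4-diol, in which the unhindered primary alcohol is oxidised first and the aldehyde is trapped at once as lactol 6, which masks the benzylic hydroxyl and is oxidised on to the lactone with the cis C4/C5 relationship kept.

Step 4
Reactants: 7 (4S,5R)-5-(4-benzyloxy-3-methoxyphenyl)-4-methyloxolan-2-one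
Product: 9 (3S,4S,5R)-5-(4-benzyloxy-3-methoxyphenyl)-3,4-dimethyloxolan-2-one, via lithium enolate 8 (not isolated)
Conditions: LiN(SiMe3)2 (1.1 equiv), THF, −78 °C; MeI, −78 → −40 °C
Reagents that add atoms: iodomethane, CI
Why: Diastereoselective lactone enolate alkylation, in which the C4 methyl and the C5 aryl group of 8 lie on the same face, so iodomethane enters from the free face and sets 3S (3,4-trans), also the thermodynamically favoured epimer.

Step 5
Reactants: 9 (3S,4S,5R)-5-(4-benzyloxy-3-methoxyphenyl)-3,4-dimethyloxolan-2-one; 10 1-benzyloxy-4-bromo-2-methoxybenzene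
Product: 12 (3S,4S,5R)-2,5-bis(4-benzyloxy-3-methoxyphenyl)-3,4-dimethyloxolan-2-ol (anomer mixture), via aryllithium 11 (not isolated)
Conditions: 10, n-BuLi, THF, −78 °C; then 9, −78 °C; AcOH/THF quench at −78 °C
Reagents that add atoms: none
Why: Bromine–lithium exchange followed by 1,2-addition of the aryllithium to the lactone carbonyl, where at −78 °C the adduct does not collapse before the cold acidic quench, so the reaction stops after one addition and C3–C5 stay unchanged (the anomeric centre is inconsequential).

Step 6
Reactants: 12 (3S,4S,5R)-2,5-bis(4-benzyloxy-3-methoxyphenyl)-3,4-dimethyloxolan-2-ol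
Product: 14 (2S,3S,4S,5R)-2,5-bis(4-benzyloxy-3-methoxyphenyl)-3,4-dimethyloxolane, via oxocarbenium ion 13 (not isolated)
Conditions: Et3SiH (5 equiv), then BF3·OEt2 (2 equiv), CH2Cl2, −78 °C; Et3N then aq NaHCO3 at −78 °C
Reagents that add atoms: none
Why: Lewis acid/silane ionic reduction of a cyclic hemiketal, in which BF3·OEt2 ionises 12 to 13, whose envelope holds both methyl groups pseudo-equatorial, and hydride enters by inside attack on the face syn to the C3 methyl and opposite the C4 methyl and the pseudo-axial C5 aryl, setting 2S (2,3-trans, 2,5-cis); the cis C4/C5 pair therefore has to come from the lactone (an all-trans lactone would end as the all-trans oxolane), and silane present before the Lewis acid at −78 °C should trap 13 before C5 can epimerise.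

Step 7
Reactants: 14 (2S,3S,4S,5R)-2,5-bis(4-benzyloxy-3-methoxyphenyl)-3,4-dimethyloxolane
Product: 15 4,4′-[(2S,3S,4S,5R)-3,4-dimethyloxolane-2,5-diyl]bis(2-methoxyphenol)
Conditions: H2 (1 atm), 10% Pd/C, EtOAc–MeOH, rt
Reagents that add atoms: none
Why: Catalytic hydrogenolysis, in which the primary O-benzyl aryl ethers are cleaved much faster than the hindered secondary C2–O and C5–O bonds of ring B, so stopping after two equivalents of H2 in a neutral solvent should leave ring B and its four stereocentres intact.

Step 8
Reactants: 15 4,4′-[(2S,3S,4S,5R)-3,4-dimethyloxolane-2,5-diyl]bis(2-methoxyphenol); 16 methyl (R)-lactate (two molecules)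
Product: 17 dimethyl (2S,2′S)-2,2′-{[(2S,3S,4S,5R)-3,4-dimethyloxolane-2,5-diyl]bis[(2-methoxy-4,1-phenylene)oxy]}dipropanoate
Conditions: 16 (3 equiv), PPh3 (3 equiv), DIAD (3 equiv), THF, 0 °C → rt
Reagents that add atoms: none
Why: Double Mitsunobu etherification, in which each phenol displaces the activated hydroxyl of 16 in an SN2 process with inversion, turning R-lactate into the two 8S aryloxy centres under nearly neutral conditions that do not disturb ring B.

Step 9
Reactants: 17 the (2S,2′S)-dimethyl dipropanoate
Product: 18 (2S,2′S)-2,2′-{[(2S,3S,4S,5R)-3,4-dimethyloxolane-2,5-diyl]bis[(2-methoxy-4,1-phenylene)oxy]}dipropanal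
Conditions: iBu2AlH (2.3 equiv), CH2Cl2, −78 °C; aq potassium sodium tartrate, −78 °C → rt; crude, used at once
Reagents that add atoms: none
Why: Partial reduction of an α-alkoxy ester with iBu2AlH, in which each ester accepts only one hydride at −78 °C and the formyl group is released only on the aqueous quench, so over-reduction is avoided and the base-free work-up without chromatography preserves the labile 8S centres.

Step 10
Reactants: 19 3,4-dimethoxyphenylmagnesium bromide (commercial THF solution)
Product: 20 3,4-dimethoxyphenyltitanium triisopropoxide (solution, prepared while 18 is being worked up)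
Conditions: ClTi(OiPr)3 (1 equiv), THF–Et2O, −78 → 0 °C; 1,4-dioxane, cannula filtration under Ar
Reagents that add atoms: chlorotitanium triisopropoxide, CC(C)O[Ti](Cl)(OC(C)C)OC(C)C
Why: Transmetalation from magnesium to tetravalent titanium, in which chloride is exchanged for the aryl group to give a weakly basic and weakly Lewis acidic aryl donor, while precipitation of the magnesium halide removes the one strongly chelating cation from the medium.

Step 11
Reactants: 18 the (2S,2′S)-dipropanal; 20 3,4-dimethoxyphenyltitanium triisopropoxide (two molecules)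
Product: 21 the target, (1R,1′R,2S,2′S)-2,2′-{[(2S,3S,4S,5R)-3,4-dimethyloxolane-2,5-diyl]bis[(2-methoxy-4,1-phenylene)oxy]}bis[1-(3,4-dimethoxyphenyl)propan-1-ol]
Conditions: 20 (4 equiv), THF, −78 °C, add 18 in THF, −78 → −10 °C; aq potassium sodium tartrate
Reagents that add atoms: none
Why: Each formyl group binds the weakly Lewis acidic tetravalent titanium centre of 20 and receives its aryl ligand at carbon in a 1,2-addition, and hydrolysis of the Ti–O bonds then frees the two benzylic alcohols; the closest known reaction type is the non-chelation-controlled addition of organotitanium triisopropoxides to α-alkoxy aldehydes. No ring is closed. Each new C7 centre is set by 1,2-induction from its own 8S neighbour: in the polar Felkin–Anh arrangement the C8–OAr bond stands perpendicular to the C=O plane and anti to the incoming aryl group, which travels along the Bürgi–Dunitz line past C8–H and not past the C9 methyl, so the anti (erythro) 7R,8S unit results. The selectivity needed is Felkin–Anh over chelate delivery (which would give threo), and it is secured by the poor donor ability of the aryl ether oxygen, by the three isopropoxide ligands that leave titanium little affinity for a second donor, and by the earlier removal of the magnesium halide that could otherwise be clamped between the formyl oxygen, the ether oxygen and the ortho-methoxy group of ring A. The two formyl groups are diastereotopic, since ring B is unsymmetrical, but they are separated by the whole core and should react independently, each under the control of its own C8. The reagent is too weakly basic to enolise the aldehyde and no acid is present, so the 8S centres and the benzylic C2–O and C5–O bonds of ring B are kept.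

Compound list
1 | 4-benzyloxy-3-methoxybenzaldehyde | COc1cc(C=O)ccc1OCc1ccccc1 | starting material
2 | (Z)-crotylboronic acid pinacol ester | C/C=C\CB1OC(C)(C)C(C)(C)O1 | starting material
3 | (1R,2S)-1-(4-benzyloxy-3-methoxyphenyl)-2-methylbut-3-en-1-ol | C=C[C@H](C)[C@@H](O)c1ccc(OCc2ccccc2)c(OC)c1 | intermediate
4 | (1R,2S)-4-(9-borabicyclo[3.3.1]nonan-9-yl)-1-(4-benzyloxy-3-methoxyphenyl)-2-methylbutan-1-ol | C1CCC2CCCC1B2CC[C@H](C)[C@@H](O)c1ccc(OCc2ccccc2)c(OC)c1 | intermediate
5 | (1R,2S)-1-(4-benzyloxy-3-methoxyphenyl)-2-methylbutane-1,4-diol | OCC[C@H](C)[C@@H](O)c1ccc(OCc2ccccc2)c(OC)c1 | intermediate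
6 | (4S,5R)-5-(4-benzyloxy-3-methoxyphenyl)-4-methyloxolan-2-ol (lactol, anomer mixture) | OC1C[C@H](C)[C@H](c2ccc(OCc3ccccc3)c(OC)c2)O1 | intermediate
7 | (4S,5R)-5-(4-benzyloxy-3-methoxyphenyl)-4-methyloxolan-2-one (4,5-cis) | O=C1C[C@H](C)[C@H](c2ccc(OCc3ccccc3)c(OC)c2)O1 | intermediate
8 | lithium enolate of 7 | [Li]OC1=C[C@H](C)[C@H](c2ccc(OCc3ccccc3)c(OC)c2)O1 | intermediate
9 | (3S,4S,5R)-5-(4-benzyloxy-3-methoxyphenyl)-3,4-dimethyloxolan-2-one (3,4-trans, 4,5-cis) | O=C1[C@@H](C)[C@H](C)[C@H](c2ccc(OCc3ccccc3)c(OC)c2)O1 | intermediate
10 | 1-benzyloxy-4-bromo-2-methoxybenzene | COc1cc(Br)ccc1OCc1ccccc1 | starting material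
11 | 4-benzyloxy-3-methoxyphenyllithium | COc1cc([Li])ccc1OCc1ccccc1 | intermediate
12 | (3S,4S,5R)-2,5-bis(4-benzyloxy-3-methoxyphenyl)-3,4-dimethyloxolan-2-ol (anomer mixture) | OC1(c2ccc(OCc3ccccc3)c(OC)c2)O[C@@H](c2ccc(OCc3ccccc3)c(OC)c2)[C@@H](C)[C@@H]1C | intermediate
13 | 2-aryl oxocarbenium ion derived from 12 (C2=O1 cation, 3S,4S,5R) | COc1cc(C2=[O+][C@@H](c3ccc(OCc4ccccc4)c(OC)c3)[C@@H](C)[C@@H]2C)ccc1OCc1ccccc1 | intermediate
14 | (2S,3S,4S,5R)-2,5-bis(4-benzyloxy-3-methoxyphenyl)-3,4-dimethyloxolane | COc1cc([C@H]2O[C@@H](c3ccc(OCc4ccccc4)c(OC)c3)[C@@H](C)[C@@H]2C)ccc1OCc1ccccc1 | intermediate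
15 | 4,4′-[(2S,3S,4S,5R)-3,4-dimethyloxolane-2,5-diyl]bis(2-methoxyphenol) | COc1cc([C@H]2O[C@@H](c3ccc(O)c(OC)c3)[C@@H](C)[C@@H]2C)ccc1O | intermediate
16 | methyl (R)-lactate | C[C@@H](O)C(=O)OC | starting material
17 | core bis[(S)-2-aryloxypropanoate] dimethyl ester | COC(=O)[C@H](C)Oc1ccc([C@H]2O[C@@H](c3ccc(O[C@@H](C)C(=O)OC)c(OC)c3)[C@@H](C)[C@@H]2C)cc1OC | intermediate
18 | core bis[(S)-2-aryloxypropanal] | O=C[C@H](C)Oc1ccc([C@H]2O[C@@H](c3ccc(O[C@@H](C)C=O)c(OC)c3)[C@@H](C)[C@@H]2C)cc1OC | intermediate
19 | 3,4-dimethoxyphenylmagnesium bromide | COc1ccc([Mg]Br)cc1OC | starting material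
20 | 3,4-dimethoxyphenyltitanium triisopropoxide | COc1ccc([Ti](OC(C)C)(OC(C)C)OC(C)C)cc1OC | intermediate
21 | target (ring B 2S,3S,4S,5R; both side chains 7R,8S) | COc1ccc([C@@H](O)[C@H](C)Oc2ccc([C@H]3O[C@@H](c4ccc(O[C@@H](C)[C@H](O)c5ccc(OC)c(OC)c5)c(OC)c4)[C@@H](C)[C@@H]3C)cc2OC)cc1OC | target

Total step count: 11. Longest linear sequence: 10 steps (steps 1–9 and 11, from 1 to 21).

Steps most likely to fail

Step 11. Two processes could erode the 7R,8S relationship: leakage through a chelated transition state (metal held between the formyl oxygen, the ether oxygen and the ortho-methoxy group of ring A), or partial enolisation of the aldehyde. Any erosion counts twice, because both ends must come out right. The fallback sets out from 17 and comes back at 21, and it sets C7 by hydride delivery instead of aryl delivery. Diester 17 is converted with MeNHOMe·HCl/iPrMgCl (THF, −20 °C) into the bis-Weinreb amide F1. Two molecules of 19 then add to give the bis(aryl ketone) F2 without over-addition. Reduction with Zn(BH4)2 in Et2O at low temperature should run under Cram chelate control, with zinc bridging the ketone and ether oxygens (helped by the ortho-methoxy group) and hydride entering past C8–H. This should give the same erythro units and thus 21.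

Step 6. Reversible opening of the p-alkoxybenzylic C5–O bond before hydride capture would epimerise C5 towards the all-trans series. Poor facial selectivity at C2 would add a further isomer.

Step 9. Over-reduction at one end together with incomplete reduction at the other would give a statistical mixture, and slow work-up would allow loss of configuration at C8. The fallback sets out from 17 and comes back at 18. LiAlH4 in THF reduces both esters fully to the bis(primary alcohol) F3, a stable compound that can be purified and stored. Dess–Martin periodinane buffered with NaHCO3 in CH2Cl2 then oxidises both ends to 18 immediately before step 11.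

Further compounds
F1 | step 11 | core bis[(S)-2-aryloxy-N-methoxy-N-methylpropanamide] | CON(C)C(=O)[C@H](C)Oc1ccc([C@H]2O[C@@H](c3ccc(O[C@@H](C)C(=O)N(C)OC)c(OC)c3)[C@@H](C)[C@@H]2C)cc1OC
F2 | step 11 | core bis[(S)-2-aryloxy-1-(3,4-dimethoxyphenyl)propan-1-one] | COc1ccc(C(=O)[C@H](C)Oc2ccc([C@H]3O[C@@H](c4ccc(O[C@@H](C)C(=O)c5ccc(OC)c(OC)c5)c(OC)c4)[C@@H](C)[C@@H]3C)cc2OC)cc1OC
F3 | step 9 | core bis[(S)-2-aryloxypropan-1-ol] | OC[C@H](C)Oc1ccc([C@H]2O[C@@H](c3ccc(O[C@@H](C)CO)c(OC)c3)[C@@H](C)[C@@H]2C)cc1OC
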